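**Retrosynthetic overview**

1. Target locants: C1 = CBr(CH2Br), C2 = CHCl, C3 = CH2, C4 = CHCl, C5 = C(CH3)(chloroethenyl), C6 = CH2. C1 is a masked carbonyl: 16 ⇐ 15 (Br2) ⇐ 14 (C2–Cl by inversion) ⇐ 13 ⇐ 12 ⇐ 10.
2. Key disconnection C3–C4: cyclohexanone 10 ⇐ 2-chloro-1-vinylcyclobutanol 8. An alkoxy radical cleaves the strained C1–C4 bond, and the C4 radical recloses 6-endo on C3 of the liberated vinyl ketone (two-carbon ring expansion).
3. Enabling feature: with C1 as C=O, atoms C1–C6–C5–C4 are the four-membered ring of a ketene/1,1-disubstituted-alkene [2+2] adduct that carries Cl on C4 next to quaternary C5, and C2–C3 are a vinyl group on C1.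
4. Ring order: cyclobutane (step 1), made chiral by desymmetrisation of the achiral ketone 5 (steps 3–4); the cyclohexane is formed and the cyclobutane consumed in step 6.
5. The chloroethenyl group is carried as a rod-like alkyne on C5: it takes the axial site (relaying C5 to C4), does not migrate in the radical step, and gives the Z-chloroalkene stereospecifically.

Key step: step 6

Assumption: silyl enyne 1 is taken as a catalogue chemical (otherwise one silylation of 2-methylbut-1-en-3-yne), and the (R,R)-amide in step 3 is assumed to give the (3R) enol ether 6; if the sense is opposite, the (S,S)-amide is used instead.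

**Route**

Step 1
Reactants: 1 trimethyl(3-methylbut-3-en-1-yn-1-yl)silane; 2 trichloroacetyl chloride
Product: 4 2,2-dichloro-3-methyl-3-[(trimethylsilyl)ethynyl]cyclobutan-1-one (racemic), via dichloroketene 3 (not isolated)
Conditions: Zn–Cu couple, POCl3, Et2O, reflux (slow addition of 2)
Reagents that add atoms: none
Why: Staudinger-type ketene–alkene [2+2] cycloaddition, in which the carbonyl carbon of dichloroketene bonds to the terminal CH2 and the CCl2 carbon to the alkene carbon that best carries positive charge (tertiary and propargylic), while the silyl-capped alkyne should be spared; the stereocentre formed is racemic and is erased in step 2.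

Step 2
Reactants: 4 2,2-dichloro-3-methyl-3-[(trimethylsilyl)ethynyl]cyclobutan-1-one
Product: 5 3-methyl-3-[(trimethylsilyl)ethynyl]cyclobutan-1-one (achiral)
Conditions: Zn dust, AcOH, 70 °C
Reagents that add atoms: none
Why: Zinc/acetic acid reductive dechlorination of an α,α-dichloroketone (through zinc enolates) should remove both chlorines and give the prochiral cyclobutanone whose two CH2 groups are enantiotopic.

Step 3
Reactants: 5 3-methyl-3-[(trimethylsilyl)ethynyl]cyclobutan-1-one
Product: 6 trimethyl({(3R)-3-methyl-3-[(trimethylsilyl)ethynyl]cyclobut-1-en-1-yl}oxy)silane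
Conditions: (R,R)-bis(1-phenylethyl)amine, n-BuLi, TMSCl (in situ quench), THF, −100 °C
Reagents that add atoms: chlorotrimethylsilane, C[Si](C)(C)Cl
Why: Enantiotopic-group-selective deprotonation of a prochiral cyclobutanone by a chiral lithium amide with in situ silylation should select one CH2 group, because ring puckering places the slim alkynyl group pseudo-axial and methyl pseudo-equatorial so that the ketone is read like a 3-monosubstituted cyclobutanone; this fixes the configuration of the quaternary carbon.

Step 4
Reactants: 6 trimethyl({(3R)-3-methyl-3-[(trimethylsilyl)ethynyl]cyclobut-1-en-1-yl}oxy)silane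
Product: 7 (2R,3S)-2-chloro-3-methyl-3-[(trimethylsilyl)ethynyl]cyclobutan-1-one
Conditions: NCS, THF, −78 to 0 °C
Reagents that add atoms: N-chlorosuccinimide, ClN1C(=O)CCC1=O
Why: Electrophilic α-chlorination of a silyl enol ether puts chlorine regiospecifically on the enol carbon next to the quaternary centre, expected anti to methyl; the configuration of this CHCl centre is of no consequence because it becomes a radical in step 6.

Step 5
Reactants: 7 (2R,3S)-2-chloro-3-methyl-3-[(trimethylsilyl)ethynyl]cyclobutan-1-one
Product: 8 (1R,2R,3S)-2-chloro-1-ethenyl-3-methyl-3-[(trimethylsilyl)ethynyl]cyclobutan-1-ol (carbinol epimer, if formed, is equally usable)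
Conditions: CH2=CHMgBr, LaCl3·2LiCl (30 mol%), THF, −78 °C; AcOH quench at −78 °C
Reagents that add atoms: vinylmagnesium bromide, C=C[Mg]Br
Why: Lanthanum-assisted Grignard 1,2-addition to the strained, highly electrophilic cyclobutanone should outrun enolisation, with vinyl entering anti to the α-chlorine, and the cold acidic quench keeps the chlorohydrin alkoxide from semibenzilic (quasi-Favorskii) ring contraction.

Step 6
Reactants: 8 (1R,2R,3S)-2-chloro-1-ethenyl-3-methyl-3-[(trimethylsilyl)ethynyl]cyclobutan-1-ol
Product: 10 (3S,4S)-4-chloro-3-methyl-3-[(trimethylsilyl)ethynyl]cyclohexan-1-one, via ring-opened chloroalkyl radical enone 9 (not isolated)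
Conditions: [Ir(dF(CF3)ppy)2(5,5'-d(CF3)bpy)]PF6 (2 mol%), 2,4,6-collidine (20 mol%), 2,4,6-triisopropylbenzenethiol (10 mol%), CH2Cl2 (0.02 M), blue LEDs, rt
Reagents that add atoms: none
Why: Photoexcited trivalent iridium with collidine removes the hydroxyl hydrogen by concerted proton-coupled electron transfer, and β-scission of the resulting cyclobutyloxy radical cleaves the C1–C2(Cl) ring bond (about 26 kcal/mol of strain released; a secondary α-chloroalkyl radical forms instead of the primary radical from the other ring bond) to unmask a vinyl ketone, radical 9. Radical 9 closes the cyclohexane by 6-endo-trig conjugate addition of the chlorine-bearing carbon to the terminal CH2 of the vinyl ketone, the endo mode being dictated by the polarity of the enone, and the α-keto radical is then reduced by divalent iridium and protonated or quenched by the thiol, so the step is a redox-neutral isomerisation. The closest known reaction type is the photocatalytic alkoxy-radical two-carbon ring expansion of 1-alkenylcycloalkanols; the 2-chloro substituent is the new element. The new CHCl stereocentre is set in a chair-like transition state in which the quaternary carbon holds methyl equatorial and the rod-like alkynyl group axial (A values about 1.7 against about 0.4 kcal/mol) and chlorine on the attacking carbon is pseudo-equatorial, which places Cl cis to the alkynyl group; the configurations at C1 and C2 of 8 are lost, so all epimers converge. The selectivities needed are cleavage toward the chlorinated carbon, endo closure, and cyclisation before hydrogen transfer; they are secured by radical stabilisation by chlorine, by the vinyl ketone acceptor, by a hindered thiol at low concentration under high dilution, and by the alkyne, which (unlike an alkenyl group) does not undergo fast 1,2-migration through a cyclopropylcarbinyl radical.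

Step 7
Reactants: 10 (3S,4S)-4-chloro-3-methyl-3-[(trimethylsilyl)ethynyl]cyclohexan-1-one
Product: 11 (3S,4S)-4-chloro-3-(chloroethynyl)-3-methylcyclohexan-1-one
Conditions: NCS, AgNO3 (10 mol%), acetone, rt
Reagents that add atoms: N-chlorosuccinimide, ClN1C(=O)CCC1=O
Why: Silver-catalysed halodesilylation (silver acetylide, then chlorine transfer from NCS) should convert the alkynylsilane directly into the 1-chloroalkyne without touching the ketone or the secondary chloride.

Step 8
Reactants: 11 (3S,4S)-4-chloro-3-(chloroethynyl)-3-methylcyclohexan-1-one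
Product: 12 (3S,4S)-4-chloro-3-[(Z)-2-chloroethenyl]-3-methylcyclohexan-1-one
Conditions: 2-nitrobenzenesulfonylhydrazide, Et3N, THF/i-PrOH, rt
Reagents that add atoms: none
Why: Diimide reduction transfers two hydrogens in a concerted syn fashion to the 1-chloroalkyne (known for 1-haloalkynes), which fixes the Z geometry stereospecifically and leaves the ketone and C–Cl bonds alone.

Step 9
Reactants: 12 (3S,4S)-4-chloro-3-[(Z)-2-chloroethenyl]-3-methylcyclohexan-1-one
Product: 13 (1S,2S)-1-chloro-2-[(Z)-2-chloroethenyl]-2-methyl-4-methylidenecyclohexane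
Conditions: Ph3PCH3Br, KOtBu (slight deficit), THF, 0 °C to rt
Reagents that add atoms: methyltriphenylphosphonium bromide, C[P+](c1ccccc1)(c1ccccc1)c1ccccc1.[Br-]
Why: Wittig methylenation of the unhindered ring ketone by the non-stabilised ylide, preformed with a slight deficit of base so that the Z-chloroalkene is not dehydrochlorinated.

Step 10
Reactants: 13 (1S,2S)-1-chloro-2-[(Z)-2-chloroethenyl]-2-methyl-4-methylidenecyclohexane
Product: 14 (1S,4S,5S)-5-chloro-4-[(Z)-2-chloroethenyl]-4-methyl-2-methylidenecyclohexan-1-ol
Conditions: SeO2 (30 mol%), t-BuOOH, CH2Cl2, rt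
Reagents that add atoms: tert-butyl hydroperoxide, CC(C)(C)OO (oxygen source, relayed by selenium dioxide, O=[Se]=O)
Why: Riley allylic oxidation (ene reaction, then [2,3]-sigmatropic shift) should hydroxylate the ring CH2 flanking the methylene on the side away from the quaternary carbon and replace its axial hydrogen, on the face anti to the 1,3-related C–Cl, which gives the axial alcohol needed for inversion.

Step 11
Reactants: 14 (1S,4S,5S)-5-chloro-4-[(Z)-2-chloroethenyl]-4-methyl-2-methylidenecyclohexan-1-ol
Product: 15 (1S,2S,4R)-2,4-dichloro-1-[(Z)-2-chloroethenyl]-1-methyl-5-methylidenecyclohexane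
Conditions: PPh3, hexachloroacetone, CH2Cl2, 0 °C to rt
Reagents that add atoms: hexachloroacetone, ClC(Cl)(Cl)C(=O)C(Cl)(Cl)Cl
Why: Appel-type chlorination with PPh3/hexachloroacetone, the reagent pair known to convert allylic alcohols into chlorides by SN2 with inversion and little allylic transposition, should turn the axial alcohol into the equatorial chloride cis to the other ring chlorine.

Step 12
Reactants: 15 (1S,2S,4R)-2,4-dichloro-1-[(Z)-2-chloroethenyl]-1-methyl-5-methylidenecyclohexane
Product: 16 (1S,2R,4S,5S)-1-bromo-1-(bromomethyl)-2,4-dichloro-5-[(Z)-2-chloroethenyl]-5-methylcyclohexane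
Conditions: Br2, CH2Cl2, −78 °C, dark
Reagents that add atoms: bromine, BrBr
Why: Electrophilic anti addition of Br2 to the only electron-rich alkene (the chloroalkene is deactivated): with both chlorines equatorial the chair is fixed, the bromonium ion forms on the open equatorial face and bromide opens it at the tertiary carbon from the axial side, which should give axial Br and equatorial CH2Br as in the target.

**Compound list**

1 | trimethyl(3-methylbut-3-en-1-yn-1-yl)silane | C=C(C)C#C[Si](C)(C)C | starting material
2 | trichloroacetyl chloride | ClC(=O)C(Cl)(Cl)Cl | starting material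
3 | dichloroketene | O=C=C(Cl)Cl | intermediate
4 | 2,2-dichloro-3-methyl-3-[(trimethylsilyl)ethynyl]cyclobutan-1-one (racemic) | CC1(C#C[Si](C)(C)C)CC(=O)C1(Cl)Cl | intermediate
5 | 3-methyl-3-[(trimethylsilyl)ethynyl]cyclobutan-1-one (achiral) | CC1(C#C[Si](C)(C)C)CC(=O)C1 | intermediate
6 | trimethyl({(3R)-3-methyl-3-[(trimethylsilyl)ethynyl]cyclobut-1-en-1-yl}oxy)silane | C[C@@]1(C#C[Si](C)(C)C)CC(O[Si](C)(C)C)=C1 | intermediate
7 | (2R,3S)-2-chloro-3-methyl-3-[(trimethylsilyl)ethynyl]cyclobutan-1-one | C[C@@]1(C#C[Si](C)(C)C)CC(=O)[C@@H]1Cl | intermediate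
8 | (1R,2R,3S)-2-chloro-1-ethenyl-3-methyl-3-[(trimethylsilyl)ethynyl]cyclobutan-1-ol | C[C@@]1(C#C[Si](C)(C)C)C[C@@](O)(C=C)[C@@H]1Cl | intermediate
9 | (2S)-1-chloro-2-methyl-4-oxo-2-[(trimethylsilyl)ethynyl]hex-5-en-1-yl radical | C=CC(=O)C[C@@](C)(C#C[Si](C)(C)C)[CH]Cl | intermediate
10 | (3S,4S)-4-chloro-3-methyl-3-[(trimethylsilyl)ethynyl]cyclohexan-1-one | C[C@@]1(C#C[Si](C)(C)C)CC(=O)CC[C@@H]1Cl | intermediate
11 | (3S,4S)-4-chloro-3-(chloroethynyl)-3-methylcyclohexan-1-one | C[C@@]1(C#CCl)CC(=O)CC[C@@H]1Cl | intermediate
12 | (3S,4S)-4-chloro-3-[(Z)-2-chloroethenyl]-3-methylcyclohexan-1-one | C[C@@]1(/C=C\Cl)CC(=O)CC[C@@H]1Cl | intermediate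
13 | (1S,2S)-1-chloro-2-[(Z)-2-chloroethenyl]-2-methyl-4-methylidenecyclohexane | C[C@@]1(/C=C\Cl)CC(=C)CC[C@@H]1Cl | intermediate
14 | (1S,4S,5S)-5-chloro-4-[(Z)-2-chloroethenyl]-4-methyl-2-methylidenecyclohexan-1-ol | C[C@@]1(/C=C\Cl)CC(=C)[C@@H](O)C[C@@H]1Cl | intermediate
15 | (1S,2S,4R)-2,4-dichloro-1-[(Z)-2-chloroethenyl]-1-methyl-5-methylidenecyclohexane | C[C@@]1(/C=C\Cl)CC(=C)[C@H](Cl)C[C@@H]1Cl | intermediate
16 | (1S,2R,4S,5S)-1-bromo-1-(bromomethyl)-2,4-dichloro-5-[(Z)-2-chloroethenyl]-5-methylcyclohexane | C[C@@]1(/C=C\Cl)C[C@@](Br)(CBr)[C@H](Cl)C[C@@H]1Cl | target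

**Step count and risks**

Total step count: 12. Longest linear sequence: 12 (the route is fully linear from 1).

Steps most likely to fail:

Step 3. The chiral base may discriminate the two enantiotopic CH2 groups poorly, because methyl and alkynyl differ less than the hydrogen and alkyl of the usual substrates, and 6 would then be of low enantiomeric purity. The fallback sets out from racemic 4 and replaces asymmetric synthesis by resolution. The enantiomers of 4 are separated by preparative chromatography on a chiral stationary phase to give (3S)-2,2-dichloro-3-methyl-3-[(trimethylsilyl)ethynyl]cyclobutan-1-one F1. Selective monodechlorination (Zn, 1 equiv, AcOH, rt) then comes back to the route at 7, formed together with its C2 epimer (2S,3S)-2-chloro-3-methyl-3-[(trimethylsilyl)ethynyl]cyclobutan-1-one F2, which converges with 7 in step 6.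

Step 6. Radical 9 may take up hydrogen before it closes (ring-opened chloromethyl enone), the vinyl ketone may oligomerise, or face selection at the new CHCl centre may be poor. The fallback sets out from 8 and separates ring opening from ring closure. Hypoiodite fragmentation (PhI(OAc)2, I2, visible light, CH2Cl2) opens the same ring bond and traps the radical as the geminal chloroiodide (5S)-6-chloro-6-iodo-5-methyl-5-[(trimethylsilyl)ethynyl]hex-1-en-3-one F3. Slow addition of Bu3SnH/AIBN (benzene, 80 °C, high dilution) then abstracts iodine and effects the same 6-endo closure through the same chair, coming back at 10.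

Step 10. The ene reaction may compete at the ring CH2 next to the quaternary carbon, the alcohol may be over-oxidised to the enone, or oxygen may be delivered to the wrong face. The fallback sets out from 12 and fixes site and face before the methylene is present. Kinetic enolisation away from the quaternary carbon (LDA, TMSCl, THF, −78 °C; ketone deprotonation outruns attack on the chloroalkene) should give {[(4S,5S)-4-chloro-5-[(Z)-2-chloroethenyl]-5-methylcyclohex-1-en-1-yl]oxy}trimethylsilane F4. Rubottom oxidation (mCPBA, then dilute acid), with the peracid expected anti to the ring C–Cl, should give (2S,4S,5S)-4-chloro-5-[(Z)-2-chloroethenyl]-2-hydroxy-5-methylcyclohexan-1-one F5. Wittig methylenation with excess Ph3P=CH2 comes back to the route at 14.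

**Further compounds**

F1 | step 3 | (3S)-2,2-dichloro-3-methyl-3-[(trimethylsilyl)ethynyl]cyclobutan-1-one | C[C@@]1(C#C[Si](C)(C)C)CC(=O)C1(Cl)Cl
F2 | step 3 | (2S,3S)-2-chloro-3-methyl-3-[(trimethylsilyl)ethynyl]cyclobutan-1-one | C[C@@]1(C#C[Si](C)(C)C)CC(=O)[C@H]1Cl
F3 | step 6 | (5S)-6-chloro-6-iodo-5-methyl-5-[(trimethylsilyl)ethynyl]hex-1-en-3-one (both C6 epimers) | C=CC(=O)C[C@@](C)(C#C[Si](C)(C)C)C(Cl)I
F4 | step 10 | {[(4S,5S)-4-chloro-5-[(Z)-2-chloroethenyl]-5-methylcyclohex-1-en-1-yl]oxy}trimethylsilane | C[C@@]1(/C=C\Cl)CC(O[Si](C)(C)C)=CC[C@@H]1Cl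
F5 | step 10 | (2S,4S,5S)-4-chloro-5-[(Z)-2-chloroethenyl]-2-hydroxy-5-methylcyclohexan-1-one | C[C@@]1(/C=C\Cl)CC(=O)[C@@H](O)C[C@@H]1Cl
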